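**Retrosynthetic overview**
- Feature: ring A (C4a, C5, C6, C7, C8, C8a) is read as a benzannulation product. C5-OH, C6-OMe, C7-OMe and C8-H are the carbonyl carbon, the two methoxy-bearing carbons and the CHCl carbon of 4-chloro-2,3-dimethoxycyclobutenone, and C4a=C8a is the enol ether double bond of a preformed ring C.
- Key disconnections: C8–C8a (Stille coupling) and C4a–C5 (6π electrocyclisation of the derived dienylketene). The chlorocyclobutenone comes from dimethyl squarate by reduction and chlorination.
- Ring C is cut to veratraldehyde and the siloxydiene (asymmetric hetero-Diels–Alder, sets C2 as S). The C8a stannane is installed through a C6 sulfone (anion stannylation, sulfinate elimination), because a direct vinylic lithiation would compete with the benzylic C2–H and the ortho positions of the dimethoxyarene.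
- Order of rings: ring B is bought with veratraldehyde, ring C is made first, ring A last. The C4 oxygen travels as a silyl ether and is unmasked and oxidised to the ketone at the end.

Key step: step 8

Assumption: the Ti(OiPr)4/(S)-BINOL catalyst is taken to add the diene to the Si face of veratraldehyde as it does with benzaldehyde-type substrates, giving 2S; the sign is to be checked on 4, and (R)-BINOL used instead if the opposite holds.

**Step 1**
Reactants: 1 3,4-dimethoxybenzaldehyde (veratraldehyde); 2 (E)-1-methoxy-3-(trimethylsilyloxy)buta-1,3-diene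
Product: 4 (S)-2-(3,4-dimethoxyphenyl)-2,3-dihydro-4H-pyran-4-one, via silylated aldol adduct 3 (not isolated)
Conditions: Ti(OiPr)4 (10 mol%), (S)-BINOL (20 mol%), CF3CO2H (cat.), 4 Å MS, Et2O, −20 °C; then CF3CO2H, CH2Cl2, 0 °C
Reagents that add atoms: none
Why: Catalytic asymmetric hetero-Diels–Alder reaction by the Mukaiyama aldol pathway, in which the BINOL–titanium Lewis acid binds the aldehyde and exposes its Si face to the diene terminus (C2 set as S), after which trifluoroacetic acid closes adduct 3 by oxa-Michael addition with loss of methanol.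

**Step 2**
Reactants: 4 (S)-2-(3,4-dimethoxyphenyl)-2,3-dihydro-4H-pyran-4-one
Product: 5 (2S,4S)-2-(3,4-dimethoxyphenyl)-3,4-dihydro-2H-pyran-4-ol
Conditions: NaBH4, CeCl3·7H2O, MeOH, −78 → −40 °C; NaHCO3 work-up
Reagents that add atoms: none
Why: Luche reduction gives clean 1,2-addition to the vinylogous ester carbonyl, and pseudo-axial hydride delivery on the half-chair with the aryl group equatorial should give the pseudo-equatorial alcohol cis to the C2 aryl group (C4 set as S by substrate control).

**Step 3**
Reactants: 5 (2S,4S)-2-(3,4-dimethoxyphenyl)-3,4-dihydro-2H-pyran-4-ol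
Product: 6 tert-butyl{[(2S,4S)-2-(3,4-dimethoxyphenyl)-3,4-dihydro-2H-pyran-4-yl]oxy}dimethylsilane
Conditions: TBSCl, imidazole, DMF, 0 °C → rt
Reagents that add atoms: tert-butyldimethylsilyl chloride (TBSCl), CC(C)(C)[Si](C)(C)Cl
Why: Imidazole-promoted silylation of the secondary allylic alcohol runs under basic conditions that leave the acid-labile enol ether and both stereocentres untouched.

**Step 4**
Reactants: 6 tert-butyl{[(2S,4S)-2-(3,4-dimethoxyphenyl)-3,4-dihydro-2H-pyran-4-yl]oxy}dimethylsilane
Product: 7 tert-butyl{[(2S,4S)-2-(3,4-dimethoxyphenyl)-6-(phenylsulfonyl)tetrahydro-2H-pyran-4-yl]oxy}dimethylsilane (both C6 epimers)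
Conditions: PhSO2H (freshly liberated from its sodium salt), CH2Cl2, 0 °C → rt
Reagents that add atoms: benzenesulfinic acid, O=S(O)c1ccccc1
Why: Markovnikov hydrosulfonylation of the enol ether (formation of an α-sulfonyl cyclic ether), in which protonation at C5 gives the C6 oxocarbenium ion that the sulfinate captures at sulfur; the C6 epimer mixture does not matter because C6 becomes sp2 again in step 5.

**Step 5**
Reactants: 7 tert-butyl{[(2S,4S)-2-(3,4-dimethoxyphenyl)-6-(phenylsulfonyl)tetrahydro-2H-pyran-4-yl]oxy}dimethylsilane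
Product: 9 tert-butyl{[(2S,4S)-2-(3,4-dimethoxyphenyl)-6-(tributylstannyl)-3,4-dihydro-2H-pyran-4-yl]oxy}dimethylsilane, via stannyl sulfone 8 (not isolated)
Conditions: LiN(iPr)2, THF, −78 °C; Bu3SnCl, −78 → 0 °C; then iPr2NEt, 50 °C
Reagents that add atoms: tributyltin chloride, CCCC[Sn](Cl)(CCCC)CCCC
Why: α-Sulfonyl carbanion stannylation followed by base-assisted loss of benzenesulfinic acid (the sulfone route to 1-stannyl glycals), in which the sulfone makes C6–H the only site the amide base can deprotonate, so the benzylic C2–H and the arene ortho positions are spared, and elimination can only take a C5 hydrogen to give the C5=C6 enol ether with tin on C6.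

**Step 6**
Reactants: 10 dimethyl squarate
Product: 11 4-hydroxy-2,3-dimethoxycyclobut-2-en-1-one (racemic)
Conditions: LiAlH(OtBu)3, THF, −78 → −20 °C; pH 7 buffer quench, used crude
Reagents that add atoms: none
Why: Chemoselective 1,2-hydride reduction of one carbonyl of the vinylogous diester by the bulky alkoxyaluminium hydride at low temperature; the new centre is racemic, which is immaterial because this carbon becomes aromatic C8.

**Step 7**
Reactants: 11 4-hydroxy-2,3-dimethoxycyclobut-2-en-1-one
Product: 12 4-chloro-2,3-dimethoxycyclobut-2-en-1-one (racemic)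
Conditions: PPh3, CCl4, CH2Cl2, 0 °C → rt; anhydrous, used at once
Reagents that add atoms: carbon tetrachloride, ClC(Cl)(Cl)Cl
Why: Appel chlorination under neutral, anhydrous conditions displaces the alkoxyphosphonium group by chloride at C4 and avoids the acid-promoted allylic transposition with loss of methanol that would lead to the methyl semisquarate.

**Step 8**
Reactants: 9 tert-butyl{[(2S,4S)-2-(3,4-dimethoxyphenyl)-6-(tributylstannyl)-3,4-dihydro-2H-pyran-4-yl]oxy}dimethylsilane; 12 4-chloro-2,3-dimethoxycyclobut-2-en-1-one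
Product: 16 (2S,4S)-4-[(tert-butyldimethylsilyl)oxy]-2-(3,4-dimethoxyphenyl)-6,7-dimethoxychroman-5-ol, via alkenylcyclobutenone 13 (not isolated), via dienylketene 14 (not isolated), via cyclohexadienone 15 (not isolated)
Conditions: PdCl2(PhCN)2 (5 mol%), tri(2-furyl)phosphine (10 mol%), dioxane, 50 °C; then 100 °C
Reagents that add atoms: none
Why: Stille cross-coupling followed by thermal cyclobutenone-to-phenol ring expansion: zerovalent palladium (formed in situ from the precatalyst) inserts into the carbonyl-activated allylic C–Cl bond of 12, the electron-rich α-alkoxyalkenyl stannane 9 transmetalates, and reductive elimination joins the cyclobutenone sp3 carbon (future C8) to C8a to give 13. Raising the temperature triggers conrotatory 4π opening of the strained ring to dienylketene 14, whose ketene carbon (future C5) bonds to the enol ether β-carbon C4a in a disrotatory 6π closure to cyclohexadienone 15, and enolisation aromatises ring A as the free C5 phenol 16. The closest known reaction type is this same palladium-catalysed coupling of 4-chloro-2-cyclobutenones with alkenyl- and heteroarylstannanes with in-situ thermolysis to oxygenated phenols. Ring A is closed as a six-membered carbocycle in the pericyclic 6π mode, pulled forward by release of ring strain and by aromatisation. No lasting stereocentre is created (the sp3 C4a of 15 is erased on tautomerisation), and C2 and C4 are spectators under these neutral conditions. The step needs coupling at the chlorine-bearing carbon and closure through the rotamer with the dihydropyranyl group turned inward: the first is fixed by the position of the C–Cl bond, the second by reversible ring opening that returns the unproductive outward ketene to 13, so the carbonyl carbon ends as C5–OH, the methoxy carbons as C6 and C7, and the former CHCl carbon as C8–H.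

**Step 9**
Reactants: 16 (2S,4S)-4-[(tert-butyldimethylsilyl)oxy]-2-(3,4-dimethoxyphenyl)-6,7-dimethoxychroman-5-ol
Product: 17 (2S,4S)-2-(3,4-dimethoxyphenyl)-6,7-dimethoxychroman-4,5-diol
Conditions: Bu4NF, AcOH (1:1), THF, 0 °C → rt; pH 7 work-up
Reagents that add atoms: none
Why: Fluoride-mediated cleavage of the Si–O bond, buffered with acetic acid so that neither phenoxide formation nor acid ionises the electron-rich benzylic C4 position; C2 and C4 are unchanged.

**Step 10**
Reactants: 17 (2S,4S)-2-(3,4-dimethoxyphenyl)-6,7-dimethoxychroman-4,5-diol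
Product: 18 (2S)-2-(3,4-dimethoxyphenyl)-5-hydroxy-6,7-dimethoxychroman-4-one (target)
Conditions: activated MnO2 (excess), CH2Cl2, rt
Reagents that add atoms: none
Why: Chemoselective heterogeneous MnO2 oxidation of the benzylic secondary alcohol, which should spare the free C5 phenol (then hydrogen-bonded to the new carbonyl) and, being neutral, should not open the flavanone ring, so C2 stays S while the C4 stereocentre is removed.

**Compound list**
1 | 3,4-dimethoxybenzaldehyde (veratraldehyde) | COc1ccc(C=O)cc1OC | starting material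
2 | (E)-1-methoxy-3-(trimethylsilyloxy)buta-1,3-diene | CO/C=C/C(=C)O[Si](C)(C)C | starting material
3 | (S,E)-5-(3,4-dimethoxyphenyl)-1-methoxy-5-[(trimethylsilyl)oxy]pent-1-en-3-one (not isolated) | COc1ccc([C@@H](O[Si](C)(C)C)CC(=O)/C=C/OC)cc1OC | intermediate
4 | (S)-2-(3,4-dimethoxyphenyl)-2,3-dihydro-4H-pyran-4-one | COc1ccc([C@@H]2CC(=O)C=CO2)cc1OC | intermediate
5 | (2S,4S)-2-(3,4-dimethoxyphenyl)-3,4-dihydro-2H-pyran-4-ol | COc1ccc([C@@H]2C[C@H](O)C=CO2)cc1OC | intermediate
6 | tert-butyl{[(2S,4S)-2-(3,4-dimethoxyphenyl)-3,4-dihydro-2H-pyran-4-yl]oxy}dimethylsilane | COc1ccc([C@@H]2C[C@H](O[Si](C)(C)C(C)(C)C)C=CO2)cc1OC | intermediate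
7 | tert-butyl{[(2S,4S)-2-(3,4-dimethoxyphenyl)-6-(phenylsulfonyl)tetrahydro-2H-pyran-4-yl]oxy}dimethylsilane (C6 epimers) | COc1ccc([C@@H]2C[C@H](O[Si](C)(C)C(C)(C)C)CC(O2)S(=O)(=O)c3ccccc3)cc1OC | intermediate
8 | tert-butyl{[(2S,4S)-2-(3,4-dimethoxyphenyl)-6-(phenylsulfonyl)-6-(tributylstannyl)tetrahydro-2H-pyran-4-yl]oxy}dimethylsilane (not isolated) | COc1ccc([C@@H]2C[C@H](O[Si](C)(C)C(C)(C)C)CC(O2)([Sn](CCCC)(CCCC)CCCC)S(=O)(=O)c3ccccc3)cc1OC | intermediate
9 | tert-butyl{[(2S,4S)-2-(3,4-dimethoxyphenyl)-6-(tributylstannyl)-3,4-dihydro-2H-pyran-4-yl]oxy}dimethylsilane | COc1ccc([C@@H]2C[C@H](O[Si](C)(C)C(C)(C)C)C=C(O2)[Sn](CCCC)(CCCC)CCCC)cc1OC | intermediate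
10 | dimethyl squarate (3,4-dimethoxycyclobut-3-ene-1,2-dione) | COC1=C(OC)C(=O)C1=O | starting material
11 | 4-hydroxy-2,3-dimethoxycyclobut-2-en-1-one (racemic) | COC1=C(OC)C(O)C1=O | intermediate
12 | 4-chloro-2,3-dimethoxycyclobut-2-en-1-one (racemic) | COC1=C(OC)C(Cl)C1=O | intermediate
13 | 4-{(2S,4S)-4-[(tert-butyldimethylsilyl)oxy]-2-(3,4-dimethoxyphenyl)-3,4-dihydro-2H-pyran-6-yl}-2,3-dimethoxycyclobut-2-en-1-one (epimers at the cyclobutenone sp3 carbon; not isolated) | COc1ccc([C@@H]2C[C@H](O[Si](C)(C)C(C)(C)C)C=C(O2)C3C(OC)=C(OC)C3=O)cc1OC | intermediate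
14 | (3E)-4-{(2S,4S)-4-[(tert-butyldimethylsilyl)oxy]-2-(3,4-dimethoxyphenyl)-3,4-dihydro-2H-pyran-6-yl}-2,3-dimethoxybuta-1,3-dien-1-one (not isolated) | COc1ccc([C@@H]2C[C@H](O[Si](C)(C)C(C)(C)C)C=C(O2)/C=C(OC)\C(OC)=C=O)cc1OC | intermediate
15 | (2S,4S)-4-[(tert-butyldimethylsilyl)oxy]-2-(3,4-dimethoxyphenyl)-6,7-dimethoxy-2,3,4,4a-tetrahydro-5H-chromen-5-one (C4a epimers; not isolated) | COc1ccc([C@@H]2C[C@H](O[Si](C)(C)C(C)(C)C)C3C(=CC(OC)=C(OC)C3=O)O2)cc1OC | intermediate
16 | (2S,4S)-4-[(tert-butyldimethylsilyl)oxy]-2-(3,4-dimethoxyphenyl)-6,7-dimethoxychroman-5-ol | COc1ccc([C@@H]2C[C@H](O[Si](C)(C)C(C)(C)C)c3c(cc(OC)c(OC)c3O)O2)cc1OC | intermediate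
17 | (2S,4S)-2-(3,4-dimethoxyphenyl)-6,7-dimethoxychroman-4,5-diol | COc1ccc([C@@H]2C[C@H](O)c3c(cc(OC)c(OC)c3O)O2)cc1OC | intermediate
18 | (2S)-2-(3,4-dimethoxyphenyl)-5-hydroxy-6,7-dimethoxychroman-4-one | COc1ccc([C@@H]2CC(=O)c3c(cc(OC)c(OC)c3O)O2)cc1OC | target

**Step count and risks**
Total step count: 10. Longest linear sequence: 8 steps (steps 1–5 and 8–10, from veratraldehyde 1); steps 6–7 are the two-step branch to 12.

Steps most likely to fail:

1. Step 8. Transmetalation may be slow, so that protodestannylation of the enol ether stannane or decomposition of the labile chloride wins. The benzylic silyl ether next to the newly formed phenol may also be lost on prolonged heating at 100 °C. Fallback (sets out from 9, comes back at 13 and then 16): the coupling is changed to a Negishi coupling and separated from the ring expansion. Tin–lithium exchange of 9 (n-BuLi, THF, −78 °C) should give the alkenyllithium F1. ZnCl2 converts it into the alkenylzinc chloride F2, which is coupled with 12 (Pd(PPh3)4, THF, 0 °C → rt) to give 13, isolated in this variant. Brief thermolysis of purified 13 in toluene at 80–100 °C, free of tin halide, then gives 16.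

2. Step 5. Stannylation of the hindered tertiary α-sulfonyl carbanion may be incomplete, or the tin group may be lost together with sulfinate instead of clean loss of benzenesulfinic acid. Fallback (sets out from 6, comes back at 16): 6 is oxidised at the enol ether (C5H5NH[CrO3Cl], NaOAc, CH2Cl2) to the δ-lactone F3. Enolisation with in-situ trapping (KN(SiMe3)2, (PhO)2P(O)Cl, THF, −78 °C) gives the ketene acetal phosphate F4. Palladium-catalysed stannylation ((Me3Sn)2, Pd(PPh3)4, LiCl, THF, reflux) gives the trimethylstannane F5, which takes the place of 9 in step 8 and gives 16. No strong base meets the benzylic C2–H or the arene in this sequence.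

3. Step 7. The activated carbinol, or the chloride once formed, may ionise with allylic transposition and loss of methanol to the semisquarate, and the chloride may hydrolyse on handling. Fallback (sets out from 11, comes back at 16): 11 is acetylated (Ac2O, pyridine, DMAP, CH2Cl2, 0 °C) to the acetate F6, a storable allylic ester. F6 replaces 12 in step 8 (Pd2(dba)3, tri(2-furyl)phosphine, LiCl, dioxane, 50 → 100 °C), with oxidative addition into the allylic C–O bond leading to the same cyclobutenyl palladium intermediate and on to 16.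

**Further compounds**
F1 | step 8 | {(2S,4S)-4-[(tert-butyldimethylsilyl)oxy]-2-(3,4-dimethoxyphenyl)-3,4-dihydro-2H-pyran-6-yl}lithium | COc1ccc([C@@H]2C[C@H](O[Si](C)(C)C(C)(C)C)C=C(O2)[Li])cc1OC
F2 | step 8 | {(2S,4S)-4-[(tert-butyldimethylsilyl)oxy]-2-(3,4-dimethoxyphenyl)-3,4-dihydro-2H-pyran-6-yl}zinc chloride | COc1ccc([C@@H]2C[C@H](O[Si](C)(C)C(C)(C)C)C=C(O2)[Zn]Cl)cc1OC
F3 | step 5 | (4S,6S)-4-[(tert-butyldimethylsilyl)oxy]-6-(3,4-dimethoxyphenyl)tetrahydro-2H-pyran-2-one | COc1ccc([C@@H]2C[C@H](O[Si](C)(C)C(C)(C)C)CC(=O)O2)cc1OC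
F4 | step 5 | (2S,4S)-4-[(tert-butyldimethylsilyl)oxy]-2-(3,4-dimethoxyphenyl)-3,4-dihydro-2H-pyran-6-yl diphenyl phosphate | COc1ccc([C@@H]2C[C@H](O[Si](C)(C)C(C)(C)C)C=C(O2)OP(=O)(Oc3ccccc3)Oc3ccccc3)cc1OC
F5 | step 5 | tert-butyl{[(2S,4S)-2-(3,4-dimethoxyphenyl)-6-(trimethylstannyl)-3,4-dihydro-2H-pyran-4-yl]oxy}dimethylsilane | COc1ccc([C@@H]2C[C@H](O[Si](C)(C)C(C)(C)C)C=C(O2)[Sn](C)(C)C)cc1OC
F6 | step 7 | 2,3-dimethoxy-4-oxocyclobut-2-en-1-yl acetate (racemic) | CC(=O)OC1C(OC)=C(OC)C1=O
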